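**Plan**
Ring letters: the upper flavan has rings A (benzo), C (pyran) and B (2-aryl). The lower epiafzelechin has rings D (benzo), F (pyran) and E (2-aryl).
Enabling feature: C4 of ring C is a doubly benzylic methine. It is bonded to C4a of ring A (para to the 7-oxygen, ortho to O1) and to C6 of ring D (between the 5- and 7-oxygens, para to O1 of ring F). Both aryl bonds can therefore come from one acetal carbon used as a 1,1-dication equivalent.
Retrosynthesis: remove the protecting groups and a C8–Br cap on ring D, then cut C4–C6(D) and C4–C4a(A) together. This opens ring C to an open-chain (S)-3-aryl-3-aryloxypropanal dimethyl acetal and 8-bromo-tri-O-benzylepiafzelechin. Then cut O1–C2 (Mitsunobu) and C3–C4 (dimethoxymethylation of a methyl ketone).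
Forward: rings A, B, D, E and F enter intact. The C2–C3–C4 chain is grown on ring B and ring A is hung on C2 through O1. Ring C is the only ring closed, in the same operation that joins the two halves.
Stereochemistry: C2 and C3 of ring F come from (−)-epiafzelechin. C2 of ring C comes from asymmetric transfer hydrogenation followed by Mitsunobu inversion. C4 comes from 1,3-induction by C2 in the cyclic cation (pseudoaxial attack, 2,4-trans).
Helpers: the C8 bromine leaves only C6 of ring D open, and a ring-B pivalate keeps C2–O1 from ionising. Both are taken out in steps 8 and 9.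

Key step: step 7

Assumption: (−)-epiafzelechin (2R,3R) is taken as a purchasable natural product, so rings D, E and F and their two stereocentres enter from the chiral pool.

Step 1
Reactants: 1 (−)-epiafzelechin
Product: 2 5,7,4'-tri-O-benzyl-(−)-epiafzelechin
Conditions: BnBr (3.3 equiv), K2CO3, DMF, 0 °C to rt
Reagents that add atoms: benzyl bromide, BrCc1ccccc1
Why: Williamson etherification in which K2CO3 deprotonates only the three phenols and leaves the secondary 3-OH untouched, as in the standard O-benzylation of flavan-3-ols, and no stereocentre is involved.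

Step 2
Reactants: 2 5,7,4'-tri-O-benzyl-(−)-epiafzelechin
Product: 3 8-bromo-5,7,4'-tri-O-benzyl-(−)-epiafzelechin
Conditions: NBS (1.0 equiv), CH2Cl2, −78 °C to rt
Reagents that add atoms: N-bromosuccinimide, O=C1CCC(=O)N1Br
Why: Electrophilic aromatic bromination of the phloroglucinol-type ring D, which in O-benzylated flavan-3-ols should take one equivalent of NBS at C8 rather than C6, so the more reactive site is capped and C6 stays open.

Step 3
Reactants: 4 4'-hydroxyacetophenone
Product: 5 4-acetylphenyl pivalate
Conditions: PivCl, Et3N, DMAP (cat.), CH2Cl2, 0 °C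
Reagents that add atoms: pivaloyl chloride, CC(C)(C)C(=O)Cl
Why: DMAP-catalysed O-acylation of a phenol, which turns the strongly donating ring-B oxygen into a nearly neutral and hindered ester that lasts through steps 4 to 7.

Step 4
Reactants: 5 4-acetylphenyl pivalate; 6 trimethyl orthoformate
Product: 7 4-(3,3-dimethoxypropanoyl)phenyl pivalate
Conditions: HC(OMe)3, BF3·OEt2, CH2Cl2, −30 to 0 °C; then 5, iPr2NEt, −78 to −20 °C
Reagents that add atoms: none
Why: Dialkoxymethylation of a methyl ketone with a preformed dialkoxycarbenium salt (a Mukaiyama-type formylation equivalent), in which the amine-generated enol is alkylated at carbon without strong base, so the aryl pivalate should survive and C4 is installed at the aldehyde oxidation level.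

Step 5
Reactants: 7 4-(3,3-dimethoxypropanoyl)phenyl pivalate
Product: 8 4-[(1R)-1-hydroxy-3,3-dimethoxypropyl]phenyl pivalate
Conditions: RuCl[(R,R)-TsDPEN](p-cymene) (1 mol %), HCO2H/Et3N 5:2, CH2Cl2, 25 °C
Reagents that add atoms: none
Why: Noyori asymmetric transfer hydrogenation, in which the CH/π contact between the cymene ligand and the aryl group fixes the ketone face, so the (R,R)-catalyst should give the (R)-carbinol just as it gives (R)-1-phenylethanol from acetophenone.

Step 6
Reactants: 8 4-[(1R)-1-hydroxy-3,3-dimethoxypropyl]phenyl pivalate; 9 3-(benzyloxy)phenol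
Product: 10 4-[(1S)-1-[3-(benzyloxy)phenoxy]-3,3-dimethoxypropyl]phenyl pivalate
Conditions: PPh3, DIAD, toluene, 0 °C to rt
Reagents that add atoms: none
Why: Mitsunobu etherification, an SN2 displacement of the oxyphosphonium group by the phenoxide with inversion (R to S) as is usual for 1-aryl-3-substituted propan-1-ols, with the acyloxy group on ring B suppressing the ionisation that erodes configuration in para-alkoxybenzylic alcohols.

Step 7
Reactants: 10 4-[(1S)-1-[3-(benzyloxy)phenoxy]-3,3-dimethoxypropyl]phenyl pivalate; 3 8-bromo-5,7,4'-tri-O-benzyl-(−)-epiafzelechin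
Product: 13 4-[(2S,4R)-7-(benzyloxy)-4-{(2R,3R)-5,7-bis(benzyloxy)-2-[4-(benzyloxy)phenyl]-8-bromo-3-hydroxychroman-6-yl}chroman-2-yl]phenyl pivalate, via 4-methoxyflavan 11 (not isolated), via flavan-4-yl cation 12 (not isolated)
Conditions: 3 (1.5 equiv), Me3SiOTf (0.3 equiv), 5 Å MS, CH2Cl2, −78 °C, slow addition of 10, then −40 °C; Et3N quench
Reagents that add atoms: none
Why: Proposed new method: Me3SiOTf ionises one methoxy group of 10 to an oxocarbenium ion, the tethered ring A attacks it through the carbon para to its benzyloxy group and ortho to O1 (intramolecular Friedel–Crafts alkylation) to give 11, and the same acid then ionises the C4–OMe bond of 11, now para to the 7-oxygen and ortho to O1, to cation 12, which C6 of 3 takes up in a second, intermolecular Friedel–Crafts alkylation. The closest known reaction types are the acid-induced cyclisation of 3-aryloxypropanal acetals to 4-alkoxychromans and the Lewis-acid union of 4-alkoxyflavans with C8-halogen-capped flavan-3-ols at C6; what is new is that both run from one acetal carbon in one flask, so ring closure and interflavan bond formation become a single event. Ring C closes in the 6-exo-trig mode with respect to the C=O+ bond, by formation of the C4–C4a bond. The one new stereocentre, C4, is controlled by C2: in the half-chair of 12 the 2-aryl group sits equatorial and the hindered nucleophile enters along the pseudoaxial line, past only the axial hydrogen at C2, which should place ring D trans to ring B and give (2S,4R). Site selectivity on ring D is secured by the C8 bromine (C6 is the only open position), that on ring A by the para-directing 7-benzyloxy group and the crowding between the two oxygens, and the order of events by the intramolecular first attack, the crowded C6 of 3 and the slow addition of 10, which also holds back self-condensation through ring A. The ring-B pivalate keeps the C2–O1 bond from ionising, so C2 is not scrambled and ring B is no nucleophile, while O-alkylation of the free 3-OH of 3 is reversible under the acid and should drain to the C–C product.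

Step 8
Reactants: 13 protected dimer (pivalate)
Product: 14 (2R,3R)-5,7-bis(benzyloxy)-6-[(2S,4R)-7-(benzyloxy)-2-(4-hydroxyphenyl)chroman-4-yl]-2-[4-(benzyloxy)phenyl]-8-bromochroman-3-ol
Conditions: LiAlH4 (3 equiv), THF, 0 °C; aqueous Rochelle salt work-up
Reagents that add atoms: none
Why: Reductive ester cleavage, in which LiAlH4 takes the aryl pivalate to an aluminium phenoxide and neopentyl alcohol without the free-phenoxide conditions that could open ring C through a ring-B quinone methide, while aryl bromide, benzyl ethers and all stereocentres are inert.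

Step 9
Reactants: 14 bromo tetrabenzyl ether
Product: 15 (2R,3R)-6-[(2S,4R)-7-hydroxy-2-(4-hydroxyphenyl)chroman-4-yl]-2-(4-hydroxyphenyl)chromane-3,5,7-triol, the target
Conditions: H2 (1 atm), Pd(OH)2/C, Et3N (1.2 equiv), THF/MeOH/H2O, rt
Reagents that add atoms: none
Why: Catalytic hydrogenolysis, the usual end game for benzyl-protected halogen-capped proanthocyanidins, should cleave the four O-benzyl bonds and the C8–Br bond in one operation with Et3N taking up HBr, while the cyclic C2–O bonds, the C4–C6 bond and the four stereocentres persist at 1 atm and rt.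

**Compound list**
1 | (−)-epiafzelechin, (2R,3R)-2-(4-hydroxyphenyl)chromane-3,5,7-triol | Oc1cc(O)c2C[C@@H](O)[C@@H](c3ccc(O)cc3)Oc2c1 | starting material
2 | 5,7,4'-tri-O-benzyl-(−)-epiafzelechin, (2R,3R)-5,7-bis(benzyloxy)-2-[4-(benzyloxy)phenyl]chroman-3-ol | O(Cc1ccccc1)c1cc(OCc2ccccc2)c2C[C@@H](O)[C@@H](c3ccc(OCc4ccccc4)cc3)Oc2c1 | intermediate
3 | 8-bromo-5,7,4'-tri-O-benzyl-(−)-epiafzelechin, (2R,3R)-5,7-bis(benzyloxy)-2-[4-(benzyloxy)phenyl]-8-bromochroman-3-ol | O(Cc1ccccc1)c1cc(OCc2ccccc2)c2C[C@@H](O)[C@@H](c3ccc(OCc4ccccc4)cc3)Oc2c1Br | intermediate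
4 | 4'-hydroxyacetophenone | CC(=O)c1ccc(O)cc1 | starting material
5 | 4-acetylphenyl pivalate | CC(=O)c1ccc(OC(=O)C(C)(C)C)cc1 | intermediate
6 | trimethyl orthoformate | COC(OC)OC | starting material
7 | 4-(3,3-dimethoxypropanoyl)phenyl pivalate | COC(OC)CC(=O)c1ccc(OC(=O)C(C)(C)C)cc1 | intermediate
8 | 4-[(1R)-1-hydroxy-3,3-dimethoxypropyl]phenyl pivalate | COC(OC)C[C@@H](O)c1ccc(OC(=O)C(C)(C)C)cc1 | intermediate
9 | 3-(benzyloxy)phenol | Oc1cccc(OCc2ccccc2)c1 | starting material
10 | 4-[(1S)-1-[3-(benzyloxy)phenoxy]-3,3-dimethoxypropyl]phenyl pivalate | COC(OC)C[C@H](Oc1cccc(OCc2ccccc2)c1)c1ccc(OC(=O)C(C)(C)C)cc1 | intermediate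
11 | (2S)-7-(benzyloxy)-4-methoxy-2-[4-(pivaloyloxy)phenyl]chroman, both C4 epimers, not isolated | COC1C[C@@H](c2ccc(OC(=O)C(C)(C)C)cc2)Oc2cc(OCc3ccccc3)ccc12 | intermediate
12 | (2S)-7-(benzyloxy)-2-[4-(pivaloyloxy)phenyl]chroman-4-ylium triflate, not isolated | [CH+]1C[C@@H](c2ccc(OC(=O)C(C)(C)C)cc2)Oc2cc(OCc3ccccc3)ccc12.[O-]S(=O)(=O)C(F)(F)F | intermediate
13 | 4-[(2S,4R)-7-(benzyloxy)-4-{(2R,3R)-5,7-bis(benzyloxy)-2-[4-(benzyloxy)phenyl]-8-bromo-3-hydroxychroman-6-yl}chroman-2-yl]phenyl pivalate | CC(C)(C)C(=O)Oc1ccc([C@@H]2C[C@@H](c3c(OCc5ccccc5)c(Br)c4c(c3OCc5ccccc5)C[C@@H](O)[C@@H](c5ccc(OCc6ccccc6)cc5)O4)c3ccc(OCc4ccccc4)cc3O2)cc1 | intermediate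
14 | (2R,3R)-5,7-bis(benzyloxy)-6-[(2S,4R)-7-(benzyloxy)-2-(4-hydroxyphenyl)chroman-4-yl]-2-[4-(benzyloxy)phenyl]-8-bromochroman-3-ol | Oc1ccc([C@@H]2C[C@@H](c3c(OCc5ccccc5)c(Br)c4c(c3OCc5ccccc5)C[C@@H](O)[C@@H](c5ccc(OCc6ccccc6)cc5)O4)c3ccc(OCc4ccccc4)cc3O2)cc1 | intermediate
15 | (2S)-7,4'-dihydroxyflavan-(4β→6)-(−)-epiafzelechin, (2R,3R)-6-[(2S,4R)-7-hydroxy-2-(4-hydroxyphenyl)chroman-4-yl]-2-(4-hydroxyphenyl)chromane-3,5,7-triol | Oc1ccc([C@@H]2C[C@@H](c3c(O)cc4c(c3O)C[C@@H](O)[C@@H](c3ccc(O)cc3)O4)c3ccc(O)cc3O2)cc1 | target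

Total step count: 9.
Longest linear sequence: 7 steps (4 to 15, steps 3 to 9).

**Steps most likely to fail**

Step 7. Several processes could spoil the cascade.
- The open-chain oxocarbenium ion may be captured by 3 before ring closure.
- It may lose a proton to an enol ether, after which the aryloxide is expelled.
- The cation may self-condense through ring A.
- The facial selectivity at C4 may be poor.

The fallback uses only known reaction types and closes ring C at the ketone level before the union. It sets out from 10.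
- The acetal is hydrolysed (PPTS, wet acetone) to 4-[(1S)-1-[3-(benzyloxy)phenoxy]-3-oxopropyl]phenyl pivalate F1.
- Pinnick oxidation (NaClO2, NaH2PO4, 2-methyl-2-butene) gives (3S)-3-[3-(benzyloxy)phenoxy]-3-[4-(pivaloyloxy)phenyl]propanoic acid F2.
- Intramolecular Friedel–Crafts acylation ((CF3CO)2O, CH2Cl2, 0 °C) gives (2S)-7-(benzyloxy)-2-[4-(pivaloyloxy)phenyl]chroman-4-one F3.
- NaBH4 gives the 2,4-cis alcohol (2S,4S)-7-(benzyloxy)-2-[4-(pivaloyloxy)phenyl]chroman-4-ol F4.
- BF3·OEt2 at −78 °C ionises this alcohol in the presence of 3, and the route is rejoined at 13.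

Step 6. The configuration may erode through an ion-pair pathway. The activated alcohol may eliminate to a styrene. Conversion at the secondary benzylic centre may be slow.

The fallback forms the aryl C–O bond instead of the alkyl C–O bond, so the carbinol configuration is retained. It sets out from 7.
- Transfer hydrogenation with RuCl[(S,S)-TsDPEN](p-cymene) gives 4-[(1S)-1-hydroxy-3,3-dimethoxypropyl]phenyl pivalate F5.
- This alcohol is O-arylated with purchased 1-(benzyloxy)-3-iodobenzene in an Ullmann-type coupling (CuI, 3,4,7,8-tetramethyl-1,10-phenanthroline, Cs2CO3, toluene, 80–110 °C).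
- Any pivalate shifted by the base is restored with pivaloyl chloride before purification, and the route is rejoined at 10.

Step 9. The C–Br cleavage may be slow and bromide may poison the catalyst. HBr may cleave the interflavan bond. The cyclic benzylic C–O bonds may be over-reduced on prolonged exposure.

The fallback separates the two reductive events and sets out from 14.
- Bromine–lithium exchange (n-BuLi, 4 equiv, THF, −78 °C, MeOH quench) gives (2R,3R)-5,7-bis(benzyloxy)-6-[(2S,4R)-7-(benzyloxy)-2-(4-hydroxyphenyl)chroman-4-yl]-2-[4-(benzyloxy)phenyl]chroman-3-ol F6.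
- This halogen-free ether is debenzylated under neutral conditions (H2, Pd/C, THF/MeOH), and the route is rejoined at 15.

**Further compounds**
F1 | step 7 | 4-[(1S)-1-[3-(benzyloxy)phenoxy]-3-oxopropyl]phenyl pivalate | O=CC[C@H](Oc1cccc(OCc2ccccc2)c1)c1ccc(OC(=O)C(C)(C)C)cc1
F2 | step 7 | (3S)-3-[3-(benzyloxy)phenoxy]-3-[4-(pivaloyloxy)phenyl]propanoic acid | OC(=O)C[C@H](Oc1cccc(OCc2ccccc2)c1)c1ccc(OC(=O)C(C)(C)C)cc1
F3 | step 7 | (2S)-7-(benzyloxy)-2-[4-(pivaloyloxy)phenyl]chroman-4-one | O=C1C[C@@H](c2ccc(OC(=O)C(C)(C)C)cc2)Oc2cc(OCc3ccccc3)ccc12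
F4 | step 7 | (2S,4S)-7-(benzyloxy)-2-[4-(pivaloyloxy)phenyl]chroman-4-ol | O[C@H]1C[C@@H](c2ccc(OC(=O)C(C)(C)C)cc2)Oc2cc(OCc3ccccc3)ccc12
F5 | step 6 | 4-[(1S)-1-hydroxy-3,3-dimethoxypropyl]phenyl pivalate | COC(OC)C[C@H](O)c1ccc(OC(=O)C(C)(C)C)cc1
F6 | step 9 | (2R,3R)-5,7-bis(benzyloxy)-6-[(2S,4R)-7-(benzyloxy)-2-(4-hydroxyphenyl)chroman-4-yl]-2-[4-(benzyloxy)phenyl]chroman-3-ol | Oc1ccc([C@@H]2C[C@@H](c3c(OCc5ccccc5)cc4c(c3OCc5ccccc5)C[C@@H](O)[C@@H](c5ccc(OCc6ccccc6)cc5)O4)c3ccc(OCc4ccccc4)cc3O2)cc1
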